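**Plan** (tetralin numbering: C1 carries the aryl group, C2 and C3 the CH2OH groups, C4 is the ring CH2; ring A is the fused arene, ring B the saturated ring)
- Cuts: the two benzyl ethers and the C2/C3 diol go back to a trans-fused gamma-lactone. Ring B of that lactone is then cut at C4–C3 and at C8a–C1, a (3+3) disconnection into a 4-alkoxy-3-methoxybenzyl cation equivalent (C4, C4a, C8a) and a lactone-fused aryl cyclopropane (C1, C2, C3).
- Enabling feature: C1 carries the electron-rich guaiacyl ring and C3 lies alpha to the lactone carbonyl, so a C1–C3 cyclopropane bond is push–pull polarised (C1 electrophilic, C3 nucleophilic once opened). In ring A, C4 is a benzylic carbon para to an alkoxy group (electrophile) and C8a is para to the methoxy group (nucleophile).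
- Forward order: aryl acrylate, cinnamyl diazoacetate, cyclopropane and lactone ring in one enantioselective carbene addition, ring B by the annulation, lactone reduced to the diol, benzyl ethers removed.
- Stereochemistry: C2 comes from the catalyst-controlled cyclopropanation and is never touched again. C3 is set by alkylation anti to the C2 substituent. C1 is reset in the Friedel–Crafts closure, aryl trans to C2.

Key step: step 6

Assumption: the (4S)-configured catalyst of step 4 is taken to give the (1R,5S,6S) lactone, the sense known for allyl diazoacetates with this catalyst family; if the sense were the opposite, the (4R) mirror-image catalyst would be used and nothing else changes.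

**Step 1**
Reactants: 1 4-(benzyloxy)-3-methoxybenzaldehyde; 2 triethyl phosphonoacetate
Product: 3 ethyl (E)-3-[4-(benzyloxy)-3-methoxyphenyl]prop-2-enoate
Conditions: NaH, THF, 0 °C → rt
Reagents that add atoms: none
Why: Horner–Wadsworth–Emmons olefination of an aromatic aldehyde with a stabilised phosphonate anion, which should give the (E)-cinnamate through the favoured anti elimination.

**Step 2**
Reactants: 3 ethyl (E)-3-[4-(benzyloxy)-3-methoxyphenyl]prop-2-enoate
Product: 4 (E)-3-[4-(benzyloxy)-3-methoxyphenyl]prop-2-en-1-ol
Conditions: i-Bu2AlH (2.2 equiv), CH2Cl2, −78 °C; aqueous Rochelle salt work-up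
Reagents that add atoms: none
Why: 1,2-reduction of the conjugated ester by i-Bu2AlH to the allylic alcohol; the alkene and the benzyl ether are inert to the hydride.

**Step 3**
Reactants: 4 (E)-3-[4-(benzyloxy)-3-methoxyphenyl]prop-2-en-1-ol; 5 glyoxylic acid chloride p-toluenesulfonylhydrazone
Product: 7 (E)-3-[4-(benzyloxy)-3-methoxyphenyl]allyl diazoacetate, via glyoxylate tosylhydrazone ester 6 (not isolated)
Conditions: 5 (1.9 equiv), PhNMe2, CH2Cl2, 0 °C; then Et3N, 0 °C → rt
Reagents that add atoms: none
Why: House–Corey–Myers diazoacetate synthesis: the acid chloride acylates the alcohol to ester 6, and triethylamine then triggers Bamford–Stevens-type loss of p-toluenesulfinate from the tosylhydrazone anion to leave the diazo ester.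

**Step 4**
Reactants: 7 (E)-3-[4-(benzyloxy)-3-methoxyphenyl]allyl diazoacetate
Product: 8 (1R,5S,6S)-6-[4-(benzyloxy)-3-methoxyphenyl]-3-oxabicyclo[3.1.0]hexan-2-one (aryl exo)
Conditions: Rh2(4S-MPPIM)4 (1 mol%; a chiral carboxamidate dimer of divalent rhodium, MPPIM = methyl 1-(3-phenylpropanoyl)-2-oxoimidazolidine-4-carboxylate), CH2Cl2, reflux, slow addition of 7 over several hours
Reagents that add atoms: none
Why: intramolecular cyclopropanation by a rhodium carbene: the concerted addition keeps the E geometry, so the aryl group ends up exo and trans to the lactone CH2, and the chiral carboxamidate ligands choose the alkene face, setting C1, C5 and C6 in one event.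

**Step 5**
Reactants: 9 4-(benzyloxy)-3-methoxybenzyl alcohol
Product: 10 4-(benzyloxy)-3-methoxybenzyl chloride
Conditions: SOCl2, CH2Cl2, 0 °C → rt; used freshly prepared
Reagents that add atoms: thionyl chloride, ClS(Cl)=O
Why: chlorodehydroxylation of an electron-rich benzylic alcohol by thionyl chloride through the chlorosulfite (nucleophilic substitution with loss of SO2).

**Step 6**
Reactants: 8 (1R,5S,6S)-6-[4-(benzyloxy)-3-methoxyphenyl]-3-oxabicyclo[3.1.0]hexan-2-one; 10 4-(benzyloxy)-3-methoxybenzyl chloride
Product: 13 all-trans aryltetralin lactone (dibenzyl ether of the conidendrin skeleton; 1R,2S,3S), via iodo silyl ketene acetal 11 (not isolated), via iodo lactone 12 (not isolated)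
Conditions: Me3SiI (1.05 equiv), 2,6-di-tert-butyl-4-methylpyridine (1.5 equiv), CH2Cl2, −78 → −40 °C; then 10 (1.1 equiv), ZnI2 (0.2 equiv), −40 °C → rt
Reagents that add atoms: iodotrimethylsilane, C[Si](C)(C)I (its silicon and iodine stay in intermediates 11 and 12 only and leave before product 13)
Why: Proposed new method: a formal (3+3) annulation by iodide relay, in which Me3SiI silylates the lactone carbonyl of 8 and iodide opens the push–pull C6–C1 bond of the cyclopropane to the gamma-iodo silyl ketene acetal 11, whose nucleophilic carbon (the future C3) is alkylated by the 4-alkoxybenzyl cation that ZnI2 frees from 10 to give 12, after which ZnI2 ionises the benzylic C–I bond and the cation (the future C1) is captured by the ring A carbon para to the methoxy group. The closest known reaction types are the opening of cyclopropyl carbonyl compounds by Me3SiI, the Lewis-acid alkylation of silyl ketene acetals by ionisable benzylic halides (Reetz type) and the acid cyclisation of 7-hydroxymatairesinol-type lactones to the conidendrin skeleton; their fusion into one cross annulation of a cyclopropane with a benzyl halide is the untested part. Ring B is the only ring closed, by a six-membered intramolecular Friedel–Crafts alkylation (cation–arene closure with the departing iodide exocyclic), while the three-membered ring is cleaved and the lactone ring is kept. C3 is set by attack of the benzyl cation on the face of the five-membered ketene acetal anti to the bulky substituent on the neighbouring C2 (trans alkylation, substrate control from the untouched C2 centre), and C1, whose cyclopropane configuration is erased on ionisation, is set in the ring closure with the aryl group pseudo-equatorial and trans to C2. The step needs the ketene acetal and not an arene to capture the benzyl cation, which its far higher nucleophilicity and the formation of 11 before 10 is added should secure, and it needs closure at C8a and not at the crowded carbon between CH2 and OMe, which para-methoxy activation and sterics should secure. The hindered pyridine takes up HI so that neither 11 nor the benzyl ethers meet free acid, and reversion of 11 to 8 is harmless because Me3SiI reopens it.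

**Step 7**
Reactants: 13 all-trans aryltetralin lactone
Product: 14 [(1R,2S,3S)-7-(benzyloxy)-1-[4-(benzyloxy)-3-methoxyphenyl]-6-methoxy-1,2,3,4-tetrahydronaphthalene-2,3-diyl]dimethanol
Conditions: LiAlH4, THF, 0 °C → rt; Fieser work-up
Reagents that add atoms: none
Why: hydride reduction of the gamma-lactone by LiAlH4 to the 1,4-diol, the known way from the conidendrin skeleton to the isolariciresinol skeleton; reduction is faster than enolisation, so C3 keeps its configuration and no stereocentre is touched.

**Step 8**
Reactants: 14 dibenzyl diol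
Product: 15 (6S,7S,8R)-8-(4-hydroxy-3-methoxyphenyl)-6,7-bis(hydroxymethyl)-3-methoxy-5,6,7,8-tetrahydronaphthalen-2-ol (isolariciresinol, the enantiomer asked for)
Conditions: H2 (1 atm), 10% Pd/C, EtOAc–MeOH, rt
Reagents that add atoms: none
Why: catalytic hydrogenolysis of the two aryl benzyl ethers over palladium on carbon; the benzylic C–C bonds and the primary alcohols are not cleaved under these mild conditions.

**Compound list**
1 | 4-(benzyloxy)-3-methoxybenzaldehyde (O-benzylvanillin) | O=Cc1ccc(OCc2ccccc2)c(OC)c1 | starting material
2 | triethyl phosphonoacetate | CCOC(=O)CP(=O)(OCC)OCC | starting material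
3 | ethyl (E)-3-[4-(benzyloxy)-3-methoxyphenyl]prop-2-enoate | CCOC(=O)/C=C/c1ccc(OCc2ccccc2)c(OC)c1 | intermediate
4 | (E)-3-[4-(benzyloxy)-3-methoxyphenyl]prop-2-en-1-ol | OC/C=C/c1ccc(OCc2ccccc2)c(OC)c1 | intermediate
5 | glyoxylic acid chloride p-toluenesulfonylhydrazone | Cc1ccc(cc1)S(=O)(=O)NN=CC(Cl)=O | starting material
6 | (E)-3-[4-(benzyloxy)-3-methoxyphenyl]allyl 2-(2-tosylhydrazinylidene)acetate | Cc1ccc(cc1)S(=O)(=O)NN=CC(=O)OC/C=C/c1ccc(OCc2ccccc2)c(OC)c1 | intermediate
7 | (E)-3-[4-(benzyloxy)-3-methoxyphenyl]allyl diazoacetate | [N-]=[N+]=CC(=O)OC/C=C/c1ccc(OCc2ccccc2)c(OC)c1 | intermediate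
8 | (1R,5S,6S)-6-[4-(benzyloxy)-3-methoxyphenyl]-3-oxabicyclo[3.1.0]hexan-2-one | O=C1OC[C@H]2[C@H](c3ccc(OCc4ccccc4)c(OC)c3)[C@@H]12 | intermediate
9 | 4-(benzyloxy)-3-methoxybenzyl alcohol | OCc1ccc(OCc2ccccc2)c(OC)c1 | starting material
10 | 4-(benzyloxy)-3-methoxybenzyl chloride | ClCc1ccc(OCc2ccccc2)c(OC)c1 | intermediate
11 | (S)-4-[(S)-[4-(benzyloxy)-3-methoxyphenyl](iodo)methyl]-2-(trimethylsilyloxy)-4,5-dihydrofuran | C[Si](C)(C)OC1=C[C@@H](CO1)[C@H](I)c1ccc(OCc2ccccc2)c(OC)c1 | intermediate
12 | (3S,4S)-3-[4-(benzyloxy)-3-methoxybenzyl]-4-[(S)-[4-(benzyloxy)-3-methoxyphenyl](iodo)methyl]dihydrofuran-2(3H)-one | O=C1OC[C@@H]([C@H](I)c2ccc(OCc3ccccc3)c(OC)c2)[C@@H]1Cc1ccc(OCc2ccccc2)c(OC)c1 | intermediate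
13 | gamma-lactone between the C3 carboxyl and the C2 hydroxymethyl group of (1R,2S,3S)-7-(benzyloxy)-1-[4-(benzyloxy)-3-methoxyphenyl]-6-methoxytetralin, all-trans and trans-fused | COc1cc([C@@H]2c3cc(OCc4ccccc4)c(OC)cc3C[C@@H]3C(=O)OC[C@@H]23)ccc1OCc1ccccc1 | intermediate
14 | [(1R,2S,3S)-7-(benzyloxy)-1-[4-(benzyloxy)-3-methoxyphenyl]-6-methoxy-1,2,3,4-tetrahydronaphthalene-2,3-diyl]dimethanol | COc1cc([C@@H]2c3cc(OCc4ccccc4)c(OC)cc3C[C@H](CO)[C@H]2CO)ccc1OCc1ccccc1 | intermediate
15 | (6S,7S,8R)-8-(4-hydroxy-3-methoxyphenyl)-6,7-bis(hydroxymethyl)-3-methoxy-5,6,7,8-tetrahydronaphthalen-2-ol | COc1cc([C@@H]2c3cc(O)c(OC)cc3C[C@H](CO)[C@H]2CO)ccc1O | target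

**Total steps:** 8
**Longest linear sequence:** 7 (steps 1, 2, 3, 4, 6, 7, 8)

**Steps most likely to fail**

1. Step 6 (proposed new method). Three processes could defeat it. The benzylic iodide of the ketene acetal may ionise before the alkylation and lose the C2 proton, which erodes the C2 stereocentre and aromatises the ring to a silyloxyfuran. The benzyl cation may be captured by arenes instead of the ketene acetal, giving oligomers. The alkylation may also show poor facial selectivity, or the benzyl ethers may be lost to acid. The fallback is stepwise and sets out from 8. Acid-catalysed methanolysis (camphorsulfonic acid, MeOH) opens the cyclopropane at the benzylic carbon to (S)-4-[(S)-[4-(benzyloxy)-3-methoxyphenyl](methoxy)methyl]dihydrofuran-2(3H)-one F1; either configuration at the methoxy-bearing carbon serves. The lithium enolate of F1 (LDA, THF, −78 °C) is alkylated with 10 (NaI, DMPU) anti to the ring substituent, the classical trans alkylation of beta-substituted butyrolactone enolates, to give the trans-3-benzyl-4-(alpha-methoxybenzyl) lactone F2. CF3CO2H in CH2Cl2 then ionises the benzylic methyl ether and closes ring B as in the conidendrin-forming cyclisation, which comes back to the route at 13.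

2. Step 4. Facial discrimination on a trans-disubstituted, electron-rich alkene may be insufficient, and carbene dimerisation may compete with ring closure. The fallback sets out from 7. Rh2(OAc)4 in CH2Cl2 gives the racemic (1R*,5S*,6S*)-6-[4-(benzyloxy)-3-methoxyphenyl]-3-oxabicyclo[3.1.0]hexan-2-one F3, whose enantiomers are separated by preparative chromatography on a chiral stationary phase; the (1R,5S,6S) enantiomer is 8.

3. Step 3. The electron-rich cinnamyl alcohol may ionise or be chlorinated by the HCl released on acylation, and the tosylhydrazone ester may fragment incompletely. The fallback sets out from 4. Diketene with a catalytic amount of DMAP in THF gives (E)-3-[4-(benzyloxy)-3-methoxyphenyl]allyl acetoacetate F4. Diazo transfer with 4-acetamidobenzenesulfonyl azide and Et3N in MeCN gives the corresponding allyl 2-diazo-3-oxobutanoate F5. LiOH in aqueous THF removes the acetyl group and comes back to the route at 7.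

**Further compounds**
F1 | step 6 | (S)-4-[(S)-[4-(benzyloxy)-3-methoxyphenyl](methoxy)methyl]dihydrofuran-2(3H)-one | O=C1C[C@@H](CO1)[C@H](OC)c1ccc(OCc2ccccc2)c(OC)c1
F2 | step 6 | (3S,4S)-3-[4-(benzyloxy)-3-methoxybenzyl]-4-[(S)-[4-(benzyloxy)-3-methoxyphenyl](methoxy)methyl]dihydrofuran-2(3H)-one | O=C1OC[C@@H]([C@H](OC)c2ccc(OCc3ccccc3)c(OC)c2)[C@@H]1Cc1ccc(OCc2ccccc2)c(OC)c1
F3 | step 4 | racemic (1R*,5S*,6S*)-6-[4-(benzyloxy)-3-methoxyphenyl]-3-oxabicyclo[3.1.0]hexan-2-one | O=C1OC[C@H]2[C@H](c3ccc(OCc4ccccc4)c(OC)c3)[C@@H]12.O=C1OC[C@@H]2[C@@H](c3ccc(OCc4ccccc4)c(OC)c3)[C@H]12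
F4 | step 3 | (E)-3-[4-(benzyloxy)-3-methoxyphenyl]allyl 3-oxobutanoate | CC(=O)CC(=O)OC/C=C/c1ccc(OCc2ccccc2)c(OC)c1
F5 | step 3 | (E)-3-[4-(benzyloxy)-3-methoxyphenyl]allyl 2-diazo-3-oxobutanoate | CC(=O)C(=[N+]=[N-])C(=O)OC/C=C/c1ccc(OCc2ccccc2)c(OC)c1
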